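**Retrosynthetic overview**

1. The strategy rests on the α-ketol pattern of the six-membered carbocycle: the tertiary carbinol C5 (OH and the C19 chain) sits next to the oxygenated C4. The ring is therefore cut at C4–C5, and an N-heterocyclic-carbene crossed benzoin closure of the acyclic keto aldehyde 21 (C1 stored as a dioxolane) forms this bond, the only ring and the C5 stereocentre in one step.
2. After closure the C4 ketone can enolize only toward C3, so Saegusa oxidation gives the C2=C3 alkene. A 1,2-reduction anti to the C5–O bond then sets C4, and unmasking C1 puts the enone in its final place.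
3. Keto aldehyde 21 comes from Weinreb amide 17 and the Grignard reagent of bromide 8. Amide 17 is built from ethyl acetoacetate (C1, C2, C5, C6) and allyl bromide (C3, C4).
4. Bromide 8 comes from pentadecanolide (C1'–C15') and but-1-yne (C16'–C19'), with the E-alkene set by dissolving-metal reduction of the alkyne.

Key step: step 14

Numbering used throughout (target numbering): C1 carbonyl, C2=C3, C4 (CHOH), C5 (C(OH)–chain), C6 (CH2); chain carbons C1'–C19'.

Assumption: the (5aS,10bR) antipode of the aminoindanol-derived triazolium salt is taken as the one that directs attack to the Re face of the C5 ketone (O > CH2–C1 > CH2–chain). If the sense of induction proves to be the reverse, the (5aR,10bS) salt replaces it in step 14 and nothing else changes.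

**Route**

Step 1
Reactants: 1 pentadecanolide
Product: 2 pentadecane-1,15-diol
Conditions: LiAlH4, THF, 0 °C → reflux; H2O/aq NaOH work-up
Reagents that add atoms: none
Why: Hydride reduction of the lactone (LiAlH4 ester reduction) opens the macrocycle to the α,ω-diol, and no other functional group is present.

Step 2
Reactants: 2 pentadecane-1,15-diol
Product: 3 15-bromopentadecan-1-ol
Conditions: 48% aq HBr (slight excess), toluene, reflux
Reagents that add atoms: hydrogen bromide, Br
Why: Monobromination of a symmetrical diol (SN2 on the protonated alcohol) in the two-phase toluene system, in which the bromo alcohol passes into the organic phase and should thereby be shielded from a second substitution.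

Step 3
Reactants: 3 15-bromopentadecan-1-ol; 4 but-1-yne
Product: 6 nonadec-16-yn-1-ol, via lithium but-1-yn-1-ide 5 (not isolated)
Conditions: 4 (3 equiv), n-BuLi (2.6 equiv), THF, −78 → 0 °C; then 3, DMPU, 0 °C → rt; aq NH4Cl
Reagents that add atoms: none
Why: SN2 alkylation of a lithium acetylide by a primary bromide in a dipolar aprotic cosolvent, one extra equivalent of acetylide serving as base for the hydroxyl, whose lithium alkoxide is a much poorer nucleophile toward the bromide than the acetylide.

Step 4
Reactants: 6 nonadec-16-yn-1-ol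
Product: 7 (E)-nonadec-16-en-1-ol
Conditions: Na, NH3(l)/THF, −33 °C; then NH4Cl
Reagents that add atoms: none
Why: Dissolving-metal reduction of a dialkyl alkyne runs through the trans-vinyl radical and anion and should give the E-alkene only, the remote alkoxide being inert.

Step 5
Reactants: 7 (E)-nonadec-16-en-1-ol
Product: 8 (E)-19-bromononadec-3-ene
Conditions: CBr4, PPh3, CH2Cl2, 0 °C → rt
Reagents that add atoms: carbon tetrabromide, BrC(Br)(Br)Br
Why: Appel bromination of a primary alcohol through the alkoxyphosphonium salt, under neutral conditions that leave the isolated E-alkene untouched.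

Step 6
Reactants: 9 ethyl acetoacetate; 10 allyl bromide
Product: 12 ethyl 3-oxohept-6-enoate, via ethyl acetoacetate dianion 11 (not isolated)
Conditions: NaH, THF, 0 °C; n-BuLi, 0 °C; then 10, 0 °C → rt; aq NH4Cl
Reagents that add atoms: none
Why: Weiler dianion alkylation, in which the γ-carbanion is the more reactive site of the dianion and is allylated selectively to give the C2–C3–C4 unit.

Step 7
Reactants: 12 ethyl 3-oxohept-6-enoate
Product: 13 ethyl 2-[2-(but-3-en-1-yl)-1,3-dioxolan-2-yl]acetate
Conditions: HOCH2CH2OH, p-toluenesulfonic acid monohydrate (cat.), toluene, reflux, Dean–Stark trap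
Reagents that add atoms: ethylene glycol, OCCO
Why: Acid-catalysed ketalization with azeotropic removal of water masks the future C1 carbonyl, while the ester and the terminal alkene do not react.

Step 8
Reactants: 13 ethyl 2-[2-(but-3-en-1-yl)-1,3-dioxolan-2-yl]acetate
Product: 15 ethyl 2-[2-(3-hydroxypropyl)-1,3-dioxolan-2-yl]acetate, via secondary ozonide 14 (not isolated)
Conditions: O3, CH2Cl2, −78 °C; then NaBH4, MeOH, −78 → 0 °C
Reagents that add atoms: ozone, [O-][O+]=O
Why: Ozonolysis of the only alkene with reductive NaBH4 work-up gives the C4 primary alcohol while the ester is reduced far more slowly at 0 °C, and the step is placed before the chain is attached so that the chain alkene never meets ozone.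

Step 9
Reactants: 15 ethyl 2-[2-(3-hydroxypropyl)-1,3-dioxolan-2-yl]acetate
Product: 16 ethyl 2-{2-[3-(tert-butyldimethylsilyloxy)propyl]-1,3-dioxolan-2-yl}acetate
Conditions: TBSCl, imidazole, DMF, rt
Reagents that add atoms: tert-butyldimethylsilyl chloride, CC(C)(C)[Si](C)(C)Cl
Why: Standard imidazole-mediated silylation of a primary alcohol, giving an ether that withstands the two organomagnesium steps that follow.

Step 10
Reactants: 16 ethyl 2-{2-[3-(tert-butyldimethylsilyloxy)propyl]-1,3-dioxolan-2-yl}acetate
Product: 17 2-{2-[3-(tert-butyldimethylsilyloxy)propyl]-1,3-dioxolan-2-yl}-N-methoxy-N-methylacetamide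
Conditions: MeNH(OMe)·HCl, i-PrMgCl, THF, −20 → 0 °C
Reagents that add atoms: N,O-dimethylhydroxylamine hydrochloride, CNOC.Cl
Why: Direct aminolysis of the ester by the chloromagnesium amide formed in the flask (Weinreb amide synthesis), which is nucleophilic and only weakly basic, so that the β-ketal is not opened by elimination.

Step 11
Reactants: 8 (E)-19-bromononadec-3-ene; 17 2-{2-[3-(tert-butyldimethylsilyloxy)propyl]-1,3-dioxolan-2-yl}-N-methoxy-N-methylacetamide
Product: 19 (E)-1-{2-[3-(tert-butyldimethylsilyloxy)propyl]-1,3-dioxolan-2-yl}henicos-18-en-2-one, via (E)-nonadec-16-enylmagnesium bromide 18 (not isolated)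
Conditions: 8, Mg turnings, THF, 45 °C; then 17, THF, 0 °C → rt; aq NH4Cl
Reagents that add atoms: none
Why: Weinreb ketone synthesis, in which the primary Grignard reagent adds once to give a stable five-membered magnesium chelate that releases the C5 ketone only on work-up, so no tertiary alcohol should form.

Step 12
Reactants: 19 (E)-1-{2-[3-(tert-butyldimethylsilyloxy)propyl]-1,3-dioxolan-2-yl}henicos-18-en-2-one
Product: 20 (E)-1-[2-(3-hydroxypropyl)-1,3-dioxolan-2-yl]henicos-18-en-2-one
Conditions: n-Bu4NF, AcOH (1:1), THF, 0 °C → rt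
Reagents that add atoms: none
Why: Fluoride-driven desilylation, buffered with acetic acid so that the β-ketal ketone is exposed neither to base (ketal opening by elimination) nor to strong acid (transketalization by the free hydroxyl).

Step 13
Reactants: 20 (E)-1-[2-(3-hydroxypropyl)-1,3-dioxolan-2-yl]henicos-18-en-2-one
Product: 21 3-{2-[(E)-2-oxohenicos-18-enyl]-1,3-dioxolan-2-yl}propanal
Conditions: Dess–Martin periodinane, NaHCO3, CH2Cl2, 0 °C → rt
Reagents that add atoms: none
Why: Dess–Martin oxidation of the primary alcohol stops at the aldehyde under buffered, near-neutral conditions that spare the ketal and the alkene, and the keto aldehyde is taken on without delay.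

Step 14
Reactants: 21 3-{2-[(E)-2-oxohenicos-18-enyl]-1,3-dioxolan-2-yl}propanal
Product: 22 (7S)-7-hydroxy-7-[(E)-nonadec-16-enyl]-1,4-dioxaspiro[4.5]decan-8-one
Conditions: (5aS,10bR)-2-(pentafluorophenyl)-5a,10b-dihydro-4H,6H-indeno[2,1-b][1,2,4]triazolo[4,3-d][1,4]oxazin-2-ium tetrafluoroborate (15 mol %), Et3N (15 mol %), degassed toluene (0.05 mol/L), rt
Reagents that add atoms: none
Why: The triazolylidene freed by Et3N adds to the C4 aldehyde, proton transfer gives the Breslow enaminol, and this acyl-anion equivalent attacks the tethered C5 ketone, after which the adduct expels the carbene and leaves the C4 ketone beside the new C5 carbinol; the closest known reaction type is the chiral triazolium-catalysed intramolecular crossed aldehyde–ketone benzoin cyclization to six-membered tertiary α-ketols. The carbocycle is closed in a 6-exo-trig mode, helped by the gem-disubstituted ketal carbon C1. The one new stereocentre, C5, is controlled by the catalyst alone because 21 is achiral: the indane-fused backbone shields one face of the enaminol and an O–H···O=C hydrogen bond holds the ketone so that its Re face is attacked, which gives 5S (7S in the spiro numbering). The step needs chemoselectivity (acyl anion from the aldehyde only, benzoin ahead of aldol) and enantioface selection; the first is secured because only the aldehyde can form a Breslow intermediate and the only closure open to it is six-membered, while the second rests on the catalyst. The weak amine base and the dilution should hold back aldol closure, opening of the β-ketal and self-benzoin of the aldehyde, and the product cannot racemize because C5 is quaternary.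

Step 15
Reactants: 22 (7S)-7-hydroxy-7-[(E)-nonadec-16-enyl]-1,4-dioxaspiro[4.5]decan-8-one
Product: 23 (7S)-7-[(E)-nonadec-16-enyl]-7,8-bis(trimethylsilyloxy)-1,4-dioxaspiro[4.5]dec-8-ene
Conditions: TMSCl (4 equiv), then LiN(i-Pr)2 (2.6 equiv), THF, −78 → 0 °C (internal quench)
Reagents that add atoms: chlorotrimethylsilane, C[Si](C)(C)Cl
Why: Kinetic enolization with in situ silyl trapping (Corey internal-quench silyl enol ether formation) can occur only toward C3 because C5 bears no hydrogen, and the tertiary alkoxide is capped at once, so that neither α-ketol rearrangement nor Lewis-acid opening of the ketal can intervene.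

Step 16
Reactants: 23 (7S)-7-[(E)-nonadec-16-enyl]-7,8-bis(trimethylsilyloxy)-1,4-dioxaspiro[4.5]dec-8-ene
Product: 24 (9S)-9-[(E)-nonadec-16-enyl]-9-(trimethylsilyloxy)-1,4-dioxaspiro[4.5]dec-6-en-8-one
Conditions: Pd(OAc)2 (1.05 equiv), dry MeCN, rt
Reagents that add atoms: none
Why: Saegusa–Ito oxidation, in which the silyl enol ether is transmetallated to an oxa-π-allyl complex of divalent palladium and β-hydride elimination toward C2 gives the C2=C3 enone, a transformation well established for 1,4-dioxaspiro[4.5]decan-8-one enol ethers.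

Step 17
Reactants: 24 (9S)-9-[(E)-nonadec-16-enyl]-9-(trimethylsilyloxy)-1,4-dioxaspiro[4.5]dec-6-en-8-one
Product: 25 (8R,9S)-9-[(E)-nonadec-16-enyl]-9-(trimethylsilyloxy)-1,4-dioxaspiro[4.5]dec-6-en-8-ol
Conditions: NaBH4, CeCl3·7H2O, MeOH/THF, −78 °C
Reagents that add atoms: none
Why: Luche 1,2-reduction of the enone, in which the chain sits pseudo-equatorial and the non-chelating C5–OSiMe3 bond pseudo-axial, so that axial hydride delivery anti to that C–O bond (polar Felkin–Anh) places the new C4 hydroxyl cis to the C5 oxygen and sets 4R.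

Step 18
Reactants: 25 (8R,9S)-9-[(E)-nonadec-16-enyl]-9-(trimethylsilyloxy)-1,4-dioxaspiro[4.5]dec-6-en-8-ol
Product: 26 (4R,5S)-4,5-dihydroxy-5-[(E)-nonadec-16-en-1-yl]cyclohex-2-en-1-one
Conditions: 0.5 mol/L aq HCl, THF, 0 °C → rt; NaHCO3 quench
Reagents that add atoms: water, O
Why: Mild acid hydrolysis cleaves the allylic ketal readily through its allyl-stabilized oxocarbenium ion and removes the labile tertiary trimethylsilyl ether at the same time, which frees the C1 carbonyl in conjugation with C2=C3 without touching either carbinol centre.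

**Compound list**

1 | pentadecanolide (oxacyclohexadecan-2-one) | O=C1CCCCCCCCCCCCCCO1 | starting material
2 | pentadecane-1,15-diol | OCCCCCCCCCCCCCCCO | intermediate
3 | 15-bromopentadecan-1-ol | OCCCCCCCCCCCCCCCBr | intermediate
4 | but-1-yne | CCC#C | starting material
5 | lithium but-1-yn-1-ide | CCC#[C-].[Li+] | intermediate (not isolated)
6 | nonadec-16-yn-1-ol | CCC#CCCCCCCCCCCCCCCCO | intermediate
7 | (E)-nonadec-16-en-1-ol | CC/C=C/CCCCCCCCCCCCCCCO | intermediate
8 | (E)-19-bromononadec-3-ene | CC/C=C/CCCCCCCCCCCCCCCBr | intermediate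
9 | ethyl acetoacetate | CCOC(=O)CC(C)=O | starting material
10 | allyl bromide | C=CCBr | starting material
11 | ethyl acetoacetate dianion (sodium lithium dienolate) | C=C([O-])C=C([O-])OCC.[Li+].[Na+] | intermediate (not isolated)
12 | ethyl 3-oxohept-6-enoate | C=CCCC(=O)CC(=O)OCC | intermediate
13 | ethyl 2-[2-(but-3-en-1-yl)-1,3-dioxolan-2-yl]acetate | CCOC(=O)CC1(CCC=C)OCCO1 | intermediate
14 | ethyl 2-{2-[2-(1,2,4-trioxolan-3-yl)ethyl]-1,3-dioxolan-2-yl}acetate (secondary ozonide) | CCOC(=O)CC1(CCC2OCOO2)OCCO1 | intermediate (not isolated)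
15 | ethyl 2-[2-(3-hydroxypropyl)-1,3-dioxolan-2-yl]acetate | CCOC(=O)CC1(CCCO)OCCO1 | intermediate
16 | ethyl 2-{2-[3-(tert-butyldimethylsilyloxy)propyl]-1,3-dioxolan-2-yl}acetate | CCOC(=O)CC1(CCCO[Si](C)(C)C(C)(C)C)OCCO1 | intermediate
17 | 2-{2-[3-(tert-butyldimethylsilyloxy)propyl]-1,3-dioxolan-2-yl}-N-methoxy-N-methylacetamide | CON(C)C(=O)CC1(CCCO[Si](C)(C)C(C)(C)C)OCCO1 | intermediate
18 | (E)-nonadec-16-enylmagnesium bromide | CC/C=C/CCCCCCCCCCCCCCC[Mg]Br | intermediate (not isolated)
19 | (E)-1-{2-[3-(tert-butyldimethylsilyloxy)propyl]-1,3-dioxolan-2-yl}henicos-18-en-2-one | CC/C=C/CCCCCCCCCCCCCCCC(=O)CC1(CCCO[Si](C)(C)C(C)(C)C)OCCO1 | intermediate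
20 | (E)-1-[2-(3-hydroxypropyl)-1,3-dioxolan-2-yl]henicos-18-en-2-one | CC/C=C/CCCCCCCCCCCCCCCC(=O)CC1(CCCO)OCCO1 | intermediate
21 | 3-{2-[(E)-2-oxohenicos-18-enyl]-1,3-dioxolan-2-yl}propanal | CC/C=C/CCCCCCCCCCCCCCCC(=O)CC1(CCC=O)OCCO1 | intermediate
22 | (7S)-7-hydroxy-7-[(E)-nonadec-16-enyl]-1,4-dioxaspiro[4.5]decan-8-one | CC/C=C/CCCCCCCCCCCCCCC[C@]1(O)CC2(CCC1=O)OCCO2 | intermediate
23 | (7S)-7-[(E)-nonadec-16-enyl]-7,8-bis(trimethylsilyloxy)-1,4-dioxaspiro[4.5]dec-8-ene | CC/C=C/CCCCCCCCCCCCCCC[C@]1(O[Si](C)(C)C)CC2(CC=C1O[Si](C)(C)C)OCCO2 | intermediate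
24 | (9S)-9-[(E)-nonadec-16-enyl]-9-(trimethylsilyloxy)-1,4-dioxaspiro[4.5]dec-6-en-8-one | CC/C=C/CCCCCCCCCCCCCCC[C@]1(O[Si](C)(C)C)CC2(C=CC1=O)OCCO2 | intermediate
25 | (8R,9S)-9-[(E)-nonadec-16-enyl]-9-(trimethylsilyloxy)-1,4-dioxaspiro[4.5]dec-6-en-8-ol | CC/C=C/CCCCCCCCCCCCCCC[C@]1(O[Si](C)(C)C)CC2(C=C[C@H]1O)OCCO2 | intermediate
26 | (4R,5S)-4,5-dihydroxy-5-[(E)-nonadec-16-en-1-yl]cyclohex-2-en-1-one | CC/C=C/CCCCCCCCCCCCCCC[C@]1(O)CC(=O)C=C[C@H]1O | target

**Step count**

Total steps: 18. Longest linear sequence: 13 steps (steps 1–5 followed by 11–18; the branch of steps 6–10 followed by 11–18 is equally long).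

**Steps most likely to fail**

Step 14. The two faces of a ketone flanked by two methylene groups may be poorly distinguished, and base-mediated aldol closure may outrun the slow addition of the Breslow intermediate to an unactivated dialkyl ketone. The fallback sets out from 21 and comes back at 22.
- Samarium diiodide (SmI2, THF/t-BuOH, −78 °C) closes the same C4–C5 bond by ketyl pinacol cyclization. The samarium-bridged diolate should give the racemic cis-diol, 7-[(E)-nonadec-16-enyl]-1,4-dioxaspiro[4.5]decane-7,8-diol F1.
- The secondary hydroxyl of F1 is esterified with (S)-2-methoxy-2-phenylacetic acid (N,N'-dicyclohexylcarbodiimide, 4-(dimethylamino)pyridine, CH2Cl2).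
- The two diastereomeric esters are separated by chromatography: the (7S,8R) ester F2 is kept and the (7R,8S) ester F3 is set aside. Analysis of the mandelate-type esters also assigns the absolute configuration.
- Saponification of F2 (LiOH, THF/H2O) gives the (7S,8R)-diol F4.
- Parikh–Doering oxidation (SO3·pyridine, DMSO, Et3N) of the secondary alcohol alone returns ketol 22.

Step 17. The silyl ether may be lost before hydride delivery, so that cerium chelation between the two oxygens directs attack to the other face, or the conformational bias may simply give poor facial selectivity. The fallback sets out from 24 and comes back at 25.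
- The (8S,9S) epimer F5 delivered by such a reduction is not discarded but inverted at C4 by Mitsunobu reaction with chloroacetic acid (PPh3, diisopropyl azodicarboxylate, toluene, 0 °C → rt) to the (8R) chloroacetate F6.
- Brief ammonolysis of F6 (NH3 in MeOH, 0 °C) cleaves the ester without touching the tertiary silyl ether and gives 25.
- The stereocentre is thus set by SN2 inversion instead of by facial selectivity.

Step 16. Palladium hydride released after β-hydride elimination may migrate the remote chain double bond or erode its E geometry, and the hindered enol ether flanked by the quaternary C5 may convert incompletely. The fallback sets out from 22, bypasses 23 and comes back at 24.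
- Direct dehydrogenation of the ketone with 2-iodoxybenzoic acid (DMSO/fluorobenzene, 65 °C) can again go only toward C3 and gives the hydroxy enone F7.
- Silylation of the tertiary hydroxyl with N-(trimethylsilyl)imidazole (CH2Cl2, rt) then gives 24 without any transition metal.

**Further compounds**

F1 | step 14 | racemic cis-7-[(E)-nonadec-16-enyl]-1,4-dioxaspiro[4.5]decane-7,8-diol (both enantiomers) | CC/C=C/CCCCCCCCCCCCCCC[C@]1(O)CC2(CC[C@H]1O)OCCO2.CC/C=C/CCCCCCCCCCCCCCC[C@@]1(O)CC2(CC[C@@H]1O)OCCO2
F2 | step 14 | (7S,8R)-7-hydroxy-7-[(E)-nonadec-16-enyl]-1,4-dioxaspiro[4.5]decan-8-yl (2S)-2-methoxy-2-phenylacetate | CC/C=C/CCCCCCCCCCCCCCC[C@]1(O)CC2(CC[C@H]1OC(=O)[C@@H](OC)c3ccccc3)OCCO2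
F3 | step 14 | (7R,8S)-7-hydroxy-7-[(E)-nonadec-16-enyl]-1,4-dioxaspiro[4.5]decan-8-yl (2S)-2-methoxy-2-phenylacetate | CC/C=C/CCCCCCCCCCCCCCC[C@@]1(O)CC2(CC[C@@H]1OC(=O)[C@@H](OC)c3ccccc3)OCCO2
F4 | step 14 | (7S,8R)-7-[(E)-nonadec-16-enyl]-1,4-dioxaspiro[4.5]decane-7,8-diol | CC/C=C/CCCCCCCCCCCCCCC[C@]1(O)CC2(CC[C@H]1O)OCCO2
F5 | step 17 | (8S,9S)-9-[(E)-nonadec-16-enyl]-9-(trimethylsilyloxy)-1,4-dioxaspiro[4.5]dec-6-en-8-ol | CC/C=C/CCCCCCCCCCCCCCC[C@]1(O[Si](C)(C)C)CC2(C=C[C@@H]1O)OCCO2
F6 | step 17 | (8R,9S)-9-[(E)-nonadec-16-enyl]-9-(trimethylsilyloxy)-1,4-dioxaspiro[4.5]dec-6-en-8-yl 2-chloroacetate | CC/C=C/CCCCCCCCCCCCCCC[C@]1(O[Si](C)(C)C)CC2(C=C[C@H]1OC(=O)CCl)OCCO2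
F7 | step 16 | (9S)-9-hydroxy-9-[(E)-nonadec-16-enyl]-1,4-dioxaspiro[4.5]dec-6-en-8-one | CC/C=C/CCCCCCCCCCCCCCC[C@]1(O)CC2(C=CC1=O)OCCO2
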